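The reading is due at 50 min, which is 20.0 min past the last reading of the spring run, the nearest recipe: same equivalents, 28 mM of electrophile against 20 mM here.

| flask | electrophile | nucleophile | remark | time |
|---|---|---|---|---|
| spring | 28 mM | 1.5 equiv | run made earlier |  |
| noon | 44 mM | 1.5 equiv | run made earlier |  |
| dusk | 20 mM | 2.2 equiv | run made earlier |  |
| flask | 20 mM | 1.50 equiv |  | 50 min |

- spring (time / min: electrophile / %, target / %): 2.50: 51.0, 20.6; 8.00: 30.0, 27.1; 15.0: 16.7, 28.9; 20.0: 10.8, 31.6; 30.0: 5.6, 32.6
- noon (time / min: electrophile / %, target / %): 2.50: 40.5, 23.5; 5.00: 30.5, 25.1; 8.00: 23.2, 27.6; 15.0: 13.2, 29.7; 30.0: 1.9, 34.2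
- dusk (time / min: electrophile / %, target / %): 6.00: 25.5, 27.8; 12.0: 9.3, 32.8; 20.0: 3.6, 33.8; 25.0: 2.4, 31.4; 30.0: 0.3, 34.8

(standard deviation of a reading: 1 percentage point)

1. part of the electrophile that has reacted at 50 min
2. share of the unused nucleophile that is free and not bound as protonated nucleophile, at 50 min

- steps under discussion: nucleophile + acid set free <-> protonated nucleophile; target <-> isomer of the product; acid set free -> by-product carried off; electrophile + nucleophile -> acid set free + target
- the earlier runs do not show how much of nucleophile is bound; that part of a forecast is a guess

How fast does the electrophile fall late in a run? Between 15.0 min and 30.0 min the spring run goes from 16.7% to 5.6%, and we treat this stretch as a pseudo-first-order decay. That gives the tail half-life h = 9.52 min.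

How many of these fit in the time left? 2.10 do, so our reckoning takes the spring run's 5.6% down to 1.30%, and c is about 98.7%.

Does the lower charge spoil this? The noon tail half-life, read the same way, is 5.36 min, shorter than h at the larger charge. Stretching h in proportion to charge gives 13.3 min and leaves 1.98%, so we put c at 98.0% to 98.7%. The readings do not show fr, so we set no number of our own for it.

The forecast gave c = 98.9% and fr = 88%, adding “The bound share is inferred”.

    nucleophile + acid set free ⇌ protonated nucleophile, settled at all times (K = 17000 L mol⁻¹)
    target ⇌ isomer of the product (K = 1.90, k = 0.0180 s⁻¹)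
    acid set free → by-product carried off (k = 0.140 s⁻¹)
    electrophile + nucleophile → acid set free + target (k = 0.180 L mol⁻¹ s⁻¹)

The flask gives c = 98.7% and fr = 82.9%. With the step from acid set free to by-product carried off struck out, c comes to 78.7%. Now we put h, a reading from the spring run at 28 mM with the scatter of those readings, to use on this flask: the flask held 10.1% of its electrophile at 25.0 min, and counting 2.63 spring half-lives from there leaves 1.64% at 50 min, where the flask holds 1.26%, so the flask's own half-life over that stretch is 8.32 min, shorter than h.

The numbers in the tables are simulated with made-up constants; scatter was added.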